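All runs stem from a simulated flask from invented constants; the scatter is artificial.

Free monomer and monomer in chains together hold the charge: the south run reads 99.2% at 4.00 h. So I follow the free monomer, and I count its halvings.

common to all: free monomer 0.011 M (fed, over 50 s)
- south: initiator 0.49 mol%; run made earlier; the fed solution adds 0.50 times the starting volume
- south-east: initiator 0.77 mol%; run made earlier; the fed solution adds 0.50 times the starting volume
- flask: initiator 0.35 mol%; the fed solution adds 0.50 times the starting volume; time 4.0 h

- south (time / h: monomer in chains / %, free monomer / %): 1.00: 77.7, 21.3; 2.00: 78.1, 21.7; 3.00: 78.3, 21.8; 4.00: 77.9, 21.3
- south-east (time / h: monomer in chains / %, free monomer / %): 0.500: 85.0, 14.6; 1.33: 85.8, 14.1; 2.50: 85.0, 15.0; 4.00: 85.1, 14.3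

(readings scatter by 0.3 percentage points)

- every charge counts on the volume at the start, and the solution that is fed holds the whole dose
- the average divides the monomer in chains by the number of chains, living and dead together; two radicals that join make one chain
- what was read earlier has a scatter of 0.3 percentage points, one standard deviation
- the earlier runs do not show the number of chains; that part of a forecast is a guess

- average number of monomer units in a chain (living and dead chains, two that joined counted as one) at 4.0 h
- part of the free monomer that has reacted at 4.0 h

I start with the main step alone: free monomer joins growing chains at a steady radical level. That loss is pseudo-first-order, so the count of halvings grows in step with the time. But the south run reads 21.3% free monomer at 1.00 h and 21.3% at 4.00 h, so its count stands still.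

Next I add a charge of initiator that gets used up. The count now ends at a finite value, as in dead-end polymerisation. I call it the stopping count n: the number of halvings of free monomer before the run stands still. The south readings average 21.5%, so n is 2.22. The south-east readings give 2.79.

Last, radicals end in pairs. Their level then goes as the root of their supply, so at one monomer charge n should go as the root of the loading. The read ratio of the counts is 1.26, and the root of the loadings is 1.25.

For the flask at 0.35 mol%, I get n = 1.87, so by my reckoning 72.6% of the free monomer should react. The forecast gives 72.5% and 300, and says of the second: “The chain count is a guess.”

The flask gives 72.5% and 207, so the forecast's chain length stands too high by a factor 1.45.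

    free monomer + growing radical → monomer in chains + growing radical, rate k1*[growing radical]*[free monomer] (k = 25900 M⁻¹ s⁻¹)
    free monomer + initiating radical → growing radical + monomer in chains (k = 1.10 × 10⁶ M⁻¹ s⁻¹)
    initiator → 2 initiating radical (k = 0.00539 s⁻¹)
    2 growing radical → dead chain (k = 7.00 × 10⁶ M⁻¹ s⁻¹)

The flask's own count is 1.86, beside my 1.87. The flask has nearly come to rest. Initiator is at 0% of its charge at 4.0 h, and the half-life of free monomer by chain growth is then 52 d, longer than 4.0 h. Ten times the time moves the reacted part from 72.5% to 72.6% and leaves the chain length at 207.

In a neighbour flask, the same recipe at 0.88 mol% of initiator, the south count gives n = 2.97, so 87.2% should react. The computed value is 87.2%.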